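The readings were computed on assumed constants; scatter was added.

Slowness is the first thing to measure here: how long one catalyst needs per passage of starting material, the inverse of its turnover frequency.

| setting | autumn | dawn | summer | midnight | ash | cedar | maple | birch |
|---|---|---|---|---|---|---|---|---|
| starting material | 28 mM | 28 mM | 28 mM | 14 mM | 28 mM | 28 mM (fed, over 2.0 min) | 28 mM | 28 mM |
| second substrate | 28 mM | 28 mM | 28 mM | 28 mM | 28.0 mM | 28.0 mM | 28.0 mM (fed, over 2.0 min) | 28.0 mM (fed, over 2.0 min) |
| free catalyst | 0.14 mM | 0.20 mM | 0.31 mM | 0.14 mM | 0.14 mM | 0.14 mM | 0.14 mM | 0.14 mM |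
| temperature | 35 °C | 46 °C | 35 °C | 46 °C |  | 40 °C |  | 40 °C |
| remark | run made earlier | run made earlier | run made earlier | run made earlier | everything together at the start at 10 °C, warmed to 40 °C at 2.0 min | all else is in the flask from the start; the feed brings no volume worth counting | the addition at 10 °C, then warmed to 40 °C; the feed brings no volume worth counting | all else is in the flask from the start; the feed brings no volume worth counting |
| time |  |  |  |  | 2.5 min | 2.5 min | 2.5 min | 2.5 min |

- autumn (time / s: target / %, side product / %): 20.0: 6, 10; 40.0: 14, 30; 50.0: 13, 36; 80.0: 23, 53; 90.0: 26, 60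
- dawn (time / s: target / %, side product / %): 10.0: 17, 13; 15.0: 22, 23; 25.0: 30, 43; 50.0: 40, 54; 90.0: 35, 54
- summer (time / s: target / %, side product / %): 10.0: 11, 8; 25.0: 27, 27; 40.0: 34, 42; 60.0: 43, 51; 90.0: 48, 51
- midnight (time / s: target / %, side product / %): 10.0: 18, 9; 15.0: 29, 16; 25.0: 41, 31; 50.0: 53, 39; 90.0: 46, 37

(standard deviation of a reading: 2 percentage points)

- in percentages every species weighs as the starting material in it: one side product counts as two

- the flask with the highest share of target in target plus side product ("all alike" if they lie within 1.5 percentage points) (ash / cedar / maple / birch / all alike)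
- share of target in target plus side product at the end, ash
- share of target in target plus side product at the end, cedar
- share of target in target plus side product at the end, maple
- share of target in target plus side product at the end, birch

Two runs at 35 °C give this pace independently. One side product counts as two, and in the dawn run it stands at 54% at 50.0 s and 54% at 90.0 s while target falls, so side product is read as formed from target plus starting material, and half of its percentage has passed the catalyst. Passages are therefore target plus half of side product. Per catalyst, autumn at 90.0 s gives 1.24 s⁻¹ and summer at 40.0 s gives 1.24 s⁻¹, and the two agree. Counting starting material gone instead, the same readings part: 1.91 s⁻¹ against 1.72 s⁻¹. That count cheats, because autumn, with more side product per target, credits its catalyst with more starting material that never passed it.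

Dawn at 25.0 s gives 2.88 s⁻¹ at 46 °C. This pace is an average over the run so far and no upper limit, since the dawn reading at 10.0 s gives a higher 3.29 s⁻¹. Interpolating the logarithm to 40 °C gives 1.82 s⁻¹. With 0.14 mM of catalyst, that makes a catalyst throughput, the run-average passage rate of that charge, of 0.255 mM s⁻¹. Cedar's feed is 0.233 mM s⁻¹, so its load, feed over throughput, is 0.914, a feed slightly below the run-average pace. This reckoning therefore places cedar between autumn's share of 30.2% and midnight's 57.6% at half the charge, and it places ash, maple and birch, which hold the whole charge of starting material from the start, near autumn's share.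

The forecast named cedar, with 70% (55% to 84%) for cedar and 33%, 30% and 28% for ash, maple and birch, holding that the feed “stays below catalyst capacity” at about 0.39 mM/s, and its cedar value stands above the range reckoned here.

The flasks give 30.5% for ash, 43.5% for cedar, 30.4% for maple and 30.5% for birch, so cedar leads, inside the reckoned range.

    second substrate + free catalyst ⇌ catalyst intermediate B (K = 95.4 M⁻¹, k = 187 M⁻¹ s⁻¹, Ea = 41.0 kJ mol⁻¹, ΔH = −8.00 kJ mol⁻¹)
    catalyst intermediate B → free catalyst + second product (k = 4.47 s⁻¹, Ea = 79.0 kJ mol⁻¹)
    starting material + target → side product (k = 2.53 M⁻¹ s⁻¹, Ea = 38.0 kJ mol⁻¹)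
    second substrate ⇌ dormant form (K = 0.740, k = 0.0109 s⁻¹, Ea = 81.0 kJ mol⁻¹, ΔH = 4.00 kJ mol⁻¹)
    catalyst intermediate A → free catalyst + target (k = 2.45 s⁻¹, Ea = 64.0 kJ mol⁻¹)
    starting material + free catalyst ⇌ catalyst intermediate A (K = 4500 M⁻¹, k = 924 M⁻¹ s⁻¹, Ea = 40.0 kJ mol⁻¹, ΔH = −42.0 kJ mol⁻¹)
    target → over-reaction product (k = 0.00209 s⁻¹, Ea = 79.0 kJ mol⁻¹)
    (constants at 40 °C)

Cedar's 43.5% belongs to a load of 0.914. The neighbouring flask, cedar with 0.24 mM of free catalyst, reckons to a throughput of 0.438 mM s⁻¹ and a load of 0.533, lighter than cedar's. It gives a share of 62.9%, with side product at 33.0%.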